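The target is read as a masked stilbene: its seven-membered carbocycle (C-7c, C-8c, C-9c, C-10c, C-8b, C-9b, C-10b) is the hydroarylation adduct of an (E)-2,4-dioxygenated styryl group on the benzofuran ring of unit c and the central benzene ring. Everything rests on closing the C-10b–C-7c bond last on the skeleton. Acid protonates C-8c, and the ortho,para-dioxygenated benzylic cation at C-7c is captured by C-10b (para to the C-13b oxygen, ortho to the furan oxygen). The same acid then epimerises both cis-dihydrobenzofurans to trans. The precursor is an open bis(cis-2,3-diaryldihydrobenzofuran) stilbene, made by one double enantioselective carbene C–H insertion and a Heck reaction.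

Key step: step 8

Labels (stilbenoid numbering):
- Unit a: C-7a (OCH carrying the 4-oxygenated ring A) and C-8a (CH carrying the 3,5-dioxygenated ring B).
- Unit b: C-7b (OCH carrying the 4-oxygenated ring C), C-8b, and the central ring D. In ring D, C-9b is bonded to C-8b, C-10b is the ring-closure carbon, C-11b carries the furan oxygen of unit a, C-12b is bonded to C-8a, C-13b carries oxygen and C-14b carries H.
- Unit c: C-7c (CH carrying the 2,4-dioxygenated ring E), C-8c (CH2) and ring G. In ring G, C-9c is bonded to C-8c, C-10c to C-8b, C-11c carries the furan oxygen of unit b and C-13c carries oxygen.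

The route is written for the enantiomer of Rh2(PTAD)4 that induces the (S) configuration at C-8a and C-8b.

Step 1
Reactants: 1 4-bromo-3,5-dimethoxybenzoic acid; 2 3,5-dimethoxybenzonitrile
Product: 4 4-(3,5-dimethoxybenzoyl)-3,5-dimethoxybenzoic acid, via ketimine 3 (not isolated)
Conditions: n-BuLi (2.1 equiv), THF, −78 °C; then 2, −78 °C → rt; then 2 M HCl, 50 °C
Reagents that add atoms: water, O
Why: Bromine–lithium exchange on the lithium carboxylate gives a 2,6-dimethoxyaryllithium that adds once to the nitrile, and hydrolysis of the ketimine should give the diaryl ketone without over-addition.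

Step 2
Reactants: 4 4-(3,5-dimethoxybenzoyl)-3,5-dimethoxybenzoic acid; 5 1-bromo-3,5-dimethoxybenzene
Product: 7 (2-bromo-4,6-dimethoxyphenyl)[4-(3,5-dimethoxybenzoyl)-3,5-dimethoxyphenyl]methanone, via acid chloride 6 (not isolated)
Conditions: (COCl)2, DMF (cat.), CH2Cl2, rt, evaporate; then 5 (1.5 equiv), AlCl3 (2.5 equiv), CH2Cl2, −10 → 0 °C; 1 M HCl
Reagents that add atoms: none
Why: Friedel–Crafts acylation of the bromodimethoxyarene should occur next to bromine, para to one methoxy group (the site between the two methoxy groups is more hindered, as in the Vilsmeier formylation of this arene), while ring D of the acid chloride is deactivated by two carbonyl groups and ring B by one, so that self-acylation should not compete.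

Step 3
Reactants: 7 (2-bromo-4,6-dimethoxyphenyl)[4-(3,5-dimethoxybenzoyl)-3,5-dimethoxyphenyl]methanone
Product: 8 (2-bromo-6-hydroxy-4-methoxyphenyl)[4-(3,5-dimethoxybenzoyl)-3-hydroxy-5-methoxyphenyl]methanone
Conditions: BCl3 (3 equiv), CH2Cl2, −78 → 0 °C; then aqueous work-up
Reagents that add atoms: none
Why: Chelation-controlled ether cleavage, in which BCl3 bound to each ketone oxygen removes only a methyl group ortho to that carbonyl: one of the two equivalent ones on ring D (the boron chelate then protects the other) and the single one on ring G.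

Step 4
Reactants: 8 (2-bromo-6-hydroxy-4-methoxyphenyl)[4-(3,5-dimethoxybenzoyl)-3-hydroxy-5-methoxyphenyl]methanone; 9 4-methoxybenzyl chloride (2.4 equiv; two molecules are incorporated, one per phenol)
Product: 10 {2-bromo-4-methoxy-6-[(4-methoxybenzyl)oxy]phenyl}{4-(3,5-dimethoxybenzoyl)-3-methoxy-5-[(4-methoxybenzyl)oxy]phenyl}methanone
Conditions: K2CO3 (3 equiv), NaI (cat.), DMF, 60 °C
Reagents that add atoms: 4-methoxybenzyl chloride (the second molecule of 9, for the second phenol), COc1ccc(CCl)cc1
Why: Twofold Williamson ether synthesis at the only two acidic sites; each benzylic CH2 introduced here becomes C-7a or C-7b with its 4-methoxyphenyl ring.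

Step 5
Reactants: 10 {2-bromo-4-methoxy-6-[(4-methoxybenzyl)oxy]phenyl}{4-(3,5-dimethoxybenzoyl)-3-methoxy-5-[(4-methoxybenzyl)oxy]phenyl}methanone
Product: 11 bis-hydrazone of 10 (both C=O replaced by C=N–NH2; geometry immaterial)
Conditions: N2H4·H2O (excess), AcOH (cat.), n-BuOH, 110 °C, sealed vessel
Reagents that add atoms: hydrazine (as the hydrate), NN; hydrazine (second molecule, for the second ketone), NN
Why: Acid-catalysed condensation of hydrazine with each of the two diaryl ketones under forcing conditions; the electron-rich aryl bromide should not undergo substitution.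

Step 6
Reactants: 11 bis-hydrazone of 10
Product: 13 (2R,3S)-6-[(2R,3S)-4-bromo-6-methoxy-2-(4-methoxyphenyl)-2,3-dihydrobenzofuran-3-yl]-3-(3,5-dimethoxyphenyl)-4-methoxy-2-(4-methoxyphenyl)-2,3-dihydrobenzofuran (both rings cis; 7aR,8aS,7bR,8bS), via bis-diazo compound 12 (not isolated)
Conditions: MnO2 (activated, excess), CH2Cl2, 0 °C → rt, filter through Celite; then slow addition to Rh2(PTAD)4 [dirhodium tetrakis((1-adamantyl)(phthalimido)acetate), 2 mol %, enantiomer giving the (8aS,8bS) product], CH2Cl2, −20 °C → rt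
Reagents that add atoms: none
Why: MnO2 dehydrogenates both hydrazones to diaryldiazomethanes, and the chiral dirhodium carboxylate converts each into a donor/donor carbene that inserts into the 1,5-related benzylic O–CH2 bond (enantioselective intramolecular C–H insertion) to give a cis-2,3-diaryldihydrobenzofuran; the catalyst sets C-8a and C-8b (both S, the two remote sites having the same local topology), C-7a and C-7b arise cis (R), and the methylene C–H activated by oxygen and 4-methoxyphenyl should be preferred over the O-methyl group on ring D.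

Step 7
Reactants: 13 bromo bis(cis-dihydrobenzofuran) (7aR,8aS,7bR,8bS); 14 2,4-dimethoxystyrene
Product: 15 (2R,3S)-6-{(2R,3S)-4-[(E)-2-(2,4-dimethoxyphenyl)ethenyl]-6-methoxy-2-(4-methoxyphenyl)-2,3-dihydrobenzofuran-3-yl}-3-(3,5-dimethoxyphenyl)-4-methoxy-2-(4-methoxyphenyl)-2,3-dihydrobenzofuran
Conditions: Pd2(dba)3 (2.5 mol %), P(t-Bu)3·HBF4 (10 mol %), Cy2NMe, 1,4-dioxane, 80 °C
Reagents that add atoms: none
Why: Mizoroki–Heck reaction of the aryl bromide with the styrene, in which syn insertion and syn β-hydride elimination give the (E)-stilbene and the amine base leaves the benzylic stereocentres untouched.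

Step 8
Reactants: 15 (E)-stilbene with two cis-dihydrobenzofurans (7aR,8aS,7bR,8bS)
Product: 17 octamethyl ether of the target (7aS,8aS,7bS,8bS,7cS; both dihydrobenzofurans trans), via cis-dihydrobenzofuran heptacycle 16 (not isolated)
Conditions: TfOH (0.5 equiv), HFIP/CH2Cl2 (1:4), 0.002 M, −30 °C; then rt
Reagents that add atoms: none
Why: TfOH protonates the stilbene at C-8c, because only this gives a cation (C-7c) stabilised by the ortho- and para-methoxy groups of ring E, and C-10b of ring D then attacks it in an intramolecular Friedel–Crafts alkylation (alkene hydroarylation), the reaction type by which ε-viniferin-type stilbenes close to ampelopsin B-type dibenzocycloheptanes. The seven-membered ring closes in a 7-endo-trig mode with respect to the former alkene, both of whose carbons (C-7c and C-8c) end up in the ring, with C-8b as the single sp3 atom of the tether. The new stereocentre C-7c is controlled by C-8b: ring D is held on one face of the ring G/dihydrofuran plane, the cation is captured with ring E pseudo-equatorial and trans to C-7b across the new ring, and because the alkylation is reversible in this medium the thermodynamically preferred (7cS) isomer should accumulate. The step needs site selectivity for C-10b over C-14b and chemoselectivity for alkene protonation over ionisation of the C-7b–O bond (after which the alkene would trap the C-7b cation as an indane). The first is secured by the C-13b methoxy group, which is buttressed by C-12b so that its methyl group shields C-14b and would be twisted out of conjugation by attack there; the second by ring E, which makes C-8c the most basic carbon, and by starting at −30 °C. On warming, the same acid reversibly ionises the C-7a–O and C-7b–O bonds (4-methoxybenzyl cations that can only reclose on the same phenol oxygen), so both dihydrobenzofurans should relax from cis to trans while C-8a and C-8b stay untouched.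

Step 9
Reactants: 17 octamethyl ether of the target
Product: 18 CNP0154774.1 (7aS,8aS,7bS,8bS,7cS)
Conditions: BBr3 (24 equiv), CH2Cl2, −78 °C → rt; then ice-water
Reagents that add atoms: none
Why: Lewis acid-mediated cleavage of all eight aryl methyl ethers by bromide attack on the boron-complexed methyl groups; no alkene is left, and any reversible opening of a dihydrobenzofuran at C-7 can only reclose to the same trans ring, so the five stereocentres should be kept.

Compound list
1 | 4-bromo-3,5-dimethoxybenzoic acid | COc1cc(C(=O)O)cc(OC)c1Br | starting material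
2 | 3,5-dimethoxybenzonitrile | COc1cc(C#N)cc(OC)c1 | starting material
3 | 4-[(3,5-dimethoxyphenyl)(imino)methyl]-3,5-dimethoxybenzoic acid (ketimine; dilithium salt before the acid quench) | COc1cc(cc(OC)c1)C(=N)c1c(OC)cc(cc1OC)C(=O)O | intermediate (not isolated)
4 | 4-(3,5-dimethoxybenzoyl)-3,5-dimethoxybenzoic acid | COc1cc(cc(OC)c1)C(=O)c1c(OC)cc(cc1OC)C(=O)O | intermediate
5 | 1-bromo-3,5-dimethoxybenzene | COc1cc(Br)cc(OC)c1 | starting material
6 | 4-(3,5-dimethoxybenzoyl)-3,5-dimethoxybenzoyl chloride | COc1cc(cc(OC)c1)C(=O)c1c(OC)cc(cc1OC)C(Cl)=O | intermediate (not isolated)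
7 | (2-bromo-4,6-dimethoxyphenyl)[4-(3,5-dimethoxybenzoyl)-3,5-dimethoxyphenyl]methanone | COc1cc(cc(OC)c1)C(=O)c1c(OC)cc(cc1OC)C(=O)c1c(Br)cc(OC)cc1OC | intermediate
8 | (2-bromo-6-hydroxy-4-methoxyphenyl)[4-(3,5-dimethoxybenzoyl)-3-hydroxy-5-methoxyphenyl]methanone | COc1cc(cc(OC)c1)C(=O)c1c(O)cc(cc1OC)C(=O)c1c(Br)cc(OC)cc1O | intermediate
9 | 4-methoxybenzyl chloride | COc1ccc(CCl)cc1 | starting material
10 | {2-bromo-4-methoxy-6-[(4-methoxybenzyl)oxy]phenyl}{4-(3,5-dimethoxybenzoyl)-3-methoxy-5-[(4-methoxybenzyl)oxy]phenyl}methanone | COc1cc(cc(OC)c1)C(=O)c1c(OCc2ccc(OC)cc2)cc(cc1OC)C(=O)c1c(Br)cc(OC)cc1OCc1ccc(OC)cc1 | intermediate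
11 | bis-hydrazone of 10 | COc1cc(cc(OC)c1)C(=NN)c1c(OCc2ccc(OC)cc2)cc(cc1OC)C(=NN)c1c(Br)cc(OC)cc1OCc1ccc(OC)cc1 | intermediate
12 | bis-diazo compound from 11 | COc1cc(cc(OC)c1)C(=[N+]=[N-])c1c(OCc2ccc(OC)cc2)cc(cc1OC)C(=[N+]=[N-])c1c(Br)cc(OC)cc1OCc1ccc(OC)cc1 | intermediate (not isolated)
13 | (2R,3S)-6-[(2R,3S)-4-bromo-6-methoxy-2-(4-methoxyphenyl)-2,3-dihydrobenzofuran-3-yl]-3-(3,5-dimethoxyphenyl)-4-methoxy-2-(4-methoxyphenyl)-2,3-dihydrobenzofuran (7aR,8aS,7bR,8bS) | COc1ccc([C@@H]2Oc3cc(cc(OC)c3[C@@H]2c2cc(OC)cc(OC)c2)[C@H]2c3c(Br)cc(OC)cc3O[C@H]2c2ccc(OC)cc2)cc1 | intermediate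
14 | 2,4-dimethoxystyrene (1-ethenyl-2,4-dimethoxybenzene) | C=Cc1ccc(OC)cc1OC | starting material
15 | (E)-stilbene: 13 with the bromine replaced by (E)-2-(2,4-dimethoxyphenyl)ethenyl (7aR,8aS,7bR,8bS) | COc1ccc([C@@H]2Oc3cc(cc(OC)c3[C@@H]2c2cc(OC)cc(OC)c2)[C@H]2c3c(/C=C/c4ccc(OC)cc4OC)cc(OC)cc3O[C@H]2c2ccc(OC)cc2)cc1 | intermediate
16 | octamethyl ether of the target skeleton with both dihydrobenzofurans cis (7aR,8aS,7bR,8bS,7cS) | COc1ccc([C@@H]2Oc3c4c(cc(OC)c3[C@@H]2c2cc(OC)cc(OC)c2)[C@H]2c3c(cc(OC)cc3O[C@H]2c2ccc(OC)cc2)C[C@H]4c2ccc(OC)cc2OC)cc1 | intermediate (not isolated)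
17 | octamethyl ether of the target (7aS,8aS,7bS,8bS,7cS) | COc1ccc([C@H]2Oc3c4c(cc(OC)c3[C@@H]2c2cc(OC)cc(OC)c2)[C@H]2c3c(cc(OC)cc3O[C@@H]2c2ccc(OC)cc2)C[C@H]4c2ccc(OC)cc2OC)cc1 | intermediate
18 | CNP0154774.1 (7aS,8aS,7bS,8bS,7cS) | Oc1ccc([C@H]2Oc3c4c(cc(O)c3[C@@H]2c2cc(O)cc(O)c2)[C@H]2c3c(cc(O)cc3O[C@@H]2c2ccc(O)cc2)C[C@H]4c2ccc(O)cc2O)cc1 | target

Total step count: 9. Longest linear sequence: 9 steps (compound 1 to compound 18).

Steps most likely to fail

Step 8. The C-7b–O bond may ionise before the alkene is protonated, so that the alkene captures the C-7b cation and the material drains into an indane; capture of the C-7c cation at C-14b is the second way the closure can go astray. The fallback sets out from 15 and comes back at 16. Dimethyldioxirane (acetone, 0 °C) should epoxidise the stilbene to the trans-epoxide F1 (either face; both converge). SnCl4 in CH2Cl2 at −78 °C opens the epoxide at C-7c, far below the temperature at which the dihydrobenzofurans ionise, and C-10b closes the seven-membered ring by Friedel–Crafts alkylation to give the C-8c alcohol F2. NaH, CS2 and MeI give the S-methyl xanthate F3, and Bu3SnH with AIBN (toluene, 80 °C; Barton–McCombie deoxygenation) removes the oxygen to give 16. This is epimerised to 17 with TfOH in HFIP/CH2Cl2 at rt, as in the second phase of step 8.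

Step 6. Facial discrimination may be lost at the two doubly ortho-substituted carbenes, a diazo group may couple with a carbene of another molecule (azine formation), or the carbene next to ring D may insert into the neighbouring O-methyl group. The fallback sets out from 8 and comes back at 17. NaBH4 (THF/MeOH) reduces both ketones to the bis(2-hydroxybenzhydrol) F4. Sodium 4-methylbenzenesulfinate in aqueous formic acid gives the bis-sulfone F5. Cs2CO3 (CH2Cl2, 0 °C) releases the two ortho-quinone methides, which undergo (4+1) annulation with the ylide of an S-(4-methoxybenzyl)sulfonium salt of an enantiopure cyclic sulfide (isothiocineole type), giving directly the bis(trans-dihydrobenzofuran) bromide F6. The Heck reaction of step 7 then gives the all-trans stilbene F7, and TfOH in HFIP/CH2Cl2 at −30 °C closes the ring to 17 with no epimerisation required.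

Step 5. Condensation may stay incomplete at the two sterically shielded carbonyl groups under conditions mild enough to spare the aryl bromide. The fallback sets out from 10 and comes back at 12. 1,2-Bis(tert-butyldimethylsilyl)hydrazine with Sc(OTf)3 (1 mol %) condenses with hindered ketones and should give the bis(N-silylhydrazone) F8. (Difluoroiodo)benzene with 2-chloropyridine (CH2Cl2, −78 °C → rt) oxidises F8 directly to the bis-diazo compound 12.

Further compounds
F1 | step 8 | trans-epoxide of 15 at C-7c/C-8c ((7cS,8cS) shown; the (7cR,8cR) diastereomer reacts likewise) | COc1ccc([C@@H]2Oc3cc(cc(OC)c3[C@@H]2c2cc(OC)cc(OC)c2)[C@H]2c3c([C@@H]5O[C@H]5c4ccc(OC)cc4OC)cc(OC)cc3O[C@H]2c2ccc(OC)cc2)cc1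
F2 | step 8 | C-8c alcohol of 16 (either C-8c epimer) | COc1ccc([C@@H]2Oc3c4c(cc(OC)c3[C@@H]2c2cc(OC)cc(OC)c2)[C@H]2c3c(cc(OC)cc3O[C@H]2c2ccc(OC)cc2)C(O)[C@H]4c2ccc(OC)cc2OC)cc1
F3 | step 8 | S-methyl xanthate of F2 | COc1ccc([C@@H]2Oc3c4c(cc(OC)c3[C@@H]2c2cc(OC)cc(OC)c2)[C@H]2c3c(cc(OC)cc3O[C@H]2c2ccc(OC)cc2)C(OC(=S)SC)[C@H]4c2ccc(OC)cc2OC)cc1
F4 | step 6 | bis(2-hydroxybenzhydrol) from 8 (carbinol centres undefined) | COc1cc(cc(OC)c1)C(O)c1c(O)cc(cc1OC)C(O)c1c(Br)cc(OC)cc1O
F5 | step 6 | bis(4-methylbenzenesulfonyl) compound from F4 | COc1cc(cc(OC)c1)C(c1c(O)cc(cc1OC)C(c1c(Br)cc(OC)cc1O)S(=O)(=O)c1ccc(C)cc1)S(=O)(=O)c1ccc(C)cc1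
F6 | step 6 | (7aS,8aS,7bS,8bS) bis(trans-dihydrobenzofuran) bromide (C-7a,C-7b epimer of 13) | COc1ccc([C@H]2Oc3cc(cc(OC)c3[C@@H]2c2cc(OC)cc(OC)c2)[C@H]2c3c(Br)cc(OC)cc3O[C@@H]2c2ccc(OC)cc2)cc1
F7 | step 6 | (7aS,8aS,7bS,8bS) (E)-stilbene (C-7a,C-7b epimer of 15) | COc1ccc([C@H]2Oc3cc(cc(OC)c3[C@@H]2c2cc(OC)cc(OC)c2)[C@H]2c3c(/C=C/c4ccc(OC)cc4OC)cc(OC)cc3O[C@@H]2c2ccc(OC)cc2)cc1
F8 | step 5 | bis(N-tert-butyldimethylsilylhydrazone) of 10 | COc1cc(cc(OC)c1)C(=NN[Si](C)(C)C(C)(C)C)c1c(OCc2ccc(OC)cc2)cc(cc1OC)C(=NN[Si](C)(C)C(C)(C)C)c1c(Br)cc(OC)cc1OCc1ccc(OC)cc1
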